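Slowness is what we have to weigh: the excess of right-handed substrate rises as left-handed product forms.

| setting | dusk | summer | midnight | flask |
|---|---|---|---|---|
| left-handed substrate | 0.50 M | 0.50 M | 0.25 M | 0.50 M |
| right-handed substrate | 0.50 M | 0.50 M | 0.25 M | 0.50 M |
| gas | 130 mM (held) | 130 mM (held) | 130 mM (held) | 130 mM (held) |
| free catalyst | 1.2 mM | 5 mM | 2.5 mM | 2.5 mM |
| remark | run made earlier | run made earlier | run made earlier |  |
| time |  |  |  | 6.0 h |

- dusk (time / h: right-handed substrate / %, left-handed substrate / %, left-handed product / %): 0.500: 49.7, 49.2, 0.5; 1.50: 50.1, 47.2, 2.1; 3.00: 49.7, 43.1, 7.3; 4.00: 49.6, 40.9, 9.2; 6.00: 49.5, 34.4, 15.8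
- summer (time / h: right-handed substrate / %, left-handed substrate / %, left-handed product / %): 0.500: 50.1, 48.6, 1.2; 0.833: 50.2, 46.4, 3.7; 1.50: 49.9, 42.1, 7.9; 3.00: 50.0, 32.0, 17.6; 6.00: 48.3, 13.0, 36.7
- midnight (time / h: right-handed substrate / %, left-handed substrate / %, left-handed product / %): 0.500: 50.3, 48.2, 1.1; 1.50: 49.5, 41.2, 8.3; 3.00: 49.4, 28.7, 20.7; 4.00: 49.6, 21.2, 28.6; 6.00: 49.0, 8.1, 41.8

(each reading ± 0.3 percentage points)

- free catalyst is single-handed; left-handed substrate and right-handed substrate are mirror images of each other, charged as a racemate, each of them at the stated concentration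
- at the start none of reagent is dissolved
- the analysis behind the earlier runs scatters by 0.3 percentage points, standard deviation
- on the list of suspects stand: free catalyst + left-handed substrate <-> catalyst intermediate A; free catalyst + right-handed substrate <-> catalyst intermediate B; reagent + catalyst intermediate A -> free catalyst + left-handed product; reagent + catalyst intermediate B -> free catalyst + right-handed product; gas <-> reagent

- whether the excess of right-handed substrate over left-handed substrate among what is left of the two reaches 99 % by 6.0 h (no / yes)
- the highest excess of right-handed substrate over left-handed substrate among what is left of the two up to 6.0 h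

Right-handed substrate is the small correction, since the summer run still holds 48.3 % at 6.00 h, so we keep it at its charge. If x is the fraction of the charge turned into left-handed product, the excess is x/(1−x), and the level asked for requires

x = 49.7 %.

The flask differs from dusk and summer in its catalyst charge, so we read their late slopes as fractions of the charge:

dusk 0.0304 h⁻¹, summer 0.0640 h⁻¹, order in catalyst 0.521.

Interpolated to this flask, that gives

0.0446 h⁻¹.

Two times now count. One is the time needed, the target x over this rate: 11.2 h. The other is the 6.0 h allowed, which is shorter. We expect no, with an excess near 36.5 %, lag uncounted.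

The forecast says no and 30 %, lower than ours, “still rising at 6 h, and nowhere near 99 %”.

    free catalyst + left-handed substrate ⇌ catalyst intermediate A (K = 19.0 M⁻¹, k = 0.810 M⁻¹ s⁻¹)
    free catalyst + right-handed substrate ⇌ catalyst intermediate B (K = 1.10 M⁻¹, k = 0.830 M⁻¹ s⁻¹)
    reagent + catalyst intermediate A → free catalyst + left-handed product (k = 0.0860 M⁻¹ s⁻¹)
    reagent + catalyst intermediate B → free catalyst + right-handed product (k = 0.0150 M⁻¹ s⁻¹)
    gas ⇌ reagent, rate k5*(csat - [reagent]) (kL = 2.60 × 10⁻⁴ s⁻¹)

The simulated flask answers no, with a top of 34.3 %. Its left-handed product at 6.00 h is 25.6 %, which is 51.5 % of the target, while the time allowed is 53.6 % of our time needed. The answer turns with time: the neighbour flask left until 25 h, longer than our time needed, holds 0 % left-handed substrate and reaches an excess of >99.9 %.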